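# Proposed total synthesis of the target

## Analysis of the target

The target consists of two bicyclic halves joined by a CH2–CH2 tether. One half is a trans-fused perhydrobenzoxepine: ring C is a cyclohexane and ring D an oxepane. The other half is a cis-fused octalone: ring A is a 2-methylcyclohexenone and ring B a cyclohexane carrying CMe2 and C(Me)OH.

The CD half holds five contiguous stereocentres:
- the quaternary C–Me ring-fusion carbon;
- the O–CH ring-fusion carbon, trans to it;
- the tether-bearing CH;
- the tertiary carbinol of ring C, whose methyl group is 1,3-diaxial to the angular methyl;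
- the CH(OH) of ring D next to the CMe2–O carbon.

The AB half holds three: the two cis ring-fusion CH groups and the tertiary carbinol of ring B, whose hydroxyl is cis to both ring-fusion hydrogens. The tether insulates the two sets from each other, so each half has to be made with its own absolute control.

Sensitive groups are the two tertiary alcohols (elimination), the tert-alkyl ether of ring D (acid), and the enone, whose γ-carbon is a ring-fusion stereocentre (base).

The difficulties are the seven-membered ether flanked by a fully substituted carbon and a carbinol, the congested ring C, and the cis ring fusion of AB next to a quaternary carbon.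

The strategy rests on one observation. If the ring-D oxygen between the CMe2 carbon and the O–CH ring-fusion carbon is deleted, ring D becomes a cyclohexanone of a trans-decalin with the substitution pattern of the Wieland–Miescher ketone. A Baeyer–Villiger oxygen insertion puts the oxygen back with retention at the ring-fusion carbon.

## Retrosynthetic reasoning

**Tether to ring A.** The target (48) is taken back to its tris-silyl ether 47, and 47 to the tertiary allylic alcohol 46. The bond cut is the one between the second tether carbon and the β-carbon of the ring-A enone. It is the only bond between the halves that ends at an sp2 carbon, and that carbon can be the carbonyl of a smaller enone (43) if the oxygen is moved by a 1,3-oxidative transposition afterwards. A cut at the ring-C end would place bond formation on a CH flanked by two fully substituted carbons. The cut gives two fragments of similar size, 43 and iodide 29 (used as alkyllithium 44), and creates no lasting stereocentre. The forward reaction must add to a hindered, enolisable ketone without epimerising its α ring-fusion centre.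

**Ring A and the cis fusion.** The cis-fused enone 43 is traced to its epimer mixture 41, and 41 to keto aldehyde 40 by opening the enone C=C (aldol condensation forward). Only one enolisable carbon of 40 can reach the aldehyde through a six-membered ring, so the closure has no regiochemical choice. The ring-fusion carbon next to the carbonyl is then corrected by kinetic protonation of enolate 42. This uses the fact that this centre is α to a ketone in 43 but only γ in the final enone.

**Ring B.** The two carbonyl groups of 40 are masked as the terminal alkenes of 38 and 37. The tertiary carbinol of 37 comes from ketone 36 by methyl addition opposite the C3 substituent. Ketone 36 comes from enone 33 by conjugate addition of the butenyl group of borane 32 (made from bromide 30) and allylation of the resulting enolate. The absolute configuration of the AB half is fixed in this one catalyst-controlled step; the rest follows from the ring.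

**Tether carbons.** Iodide 29 is taken back through 28 and 26 to aldehyde 25 and alcohol 24, a one-carbon homologation at the ring-C CH. It is placed after all ring-D chemistry so that the primary oxygen can stay protected until then.

**CMe2–O unit.** The two C–CH3 bonds of 23 are cut back to the carbonyl of lactone 20, through cyclopropane 22 and enol ether 21. This is what makes a lactone a useful precursor of the ether.

**Ring D (key disconnection).** Lactone 18 is taken back to decalone 17 by removing the ring oxygen, that is, by cutting the O–CH(ring fusion) bond and rejoining carbonyl carbon and ring-fusion carbon. What is gained is a six-membered carbocycle in place of a seven-membered heterocycle, on a rigid trans-decalin. The forward step must insert oxygen on the ring-fusion side of the ketone and not on the oxygenated side, and must keep the ring-fusion configuration.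

**α-Oxygen.** Compound 17 comes from 16, and 16 from ketone 13 through silyl enol ether 14. The C–O bond next to the carbonyl is made by axial attack on the face opposite the angular methyl, which is the configuration ring D needs.

**Ketone oxygen, ring fusion and hydroxymethyl group.** Ketone 13 comes from diol 11, and 11 from diene 9. One double hydroboration delivers the C5 oxygen, the trans ring-fusion hydrogen and the equatorial CH2OH.

**Ring C carbinol and start.** Diene 9 goes back through 8 and 7 to methyl ketone 5, and on to octalinone 3 and the Wieland–Miescher ketone 1 through dithiolane 2. The tertiary carbinol is set by enolate hydroxylation anti to the angular methyl. The enone oxygen of 1 is removed because the oxygen is needed one carbon further on.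

## Alternatives that were turned down

**Alternative 1:** Ring B is opened at the bond between the ring-fusion carbon next to the carbonyl and the gem-dimethyl carbon. The bicyclic vinylogous ester A1 then goes back to A2, a monocyclic silyl enol ether carrying a side chain with a tertiary chloride. Forward, a Lewis acid ionises the chloride and the enol carbon captures the tertiary cation, closing ring B.
- For: the most hindered C–C bond of the AB half is made intramolecularly. The tertiary carbinol is carried in with the side chain. A1 is ready for the same addition and transposition tactic that joins the halves here.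
- Against: the ionising conditions act next to a tertiary silyl ether that can ionise too. The cation can lose a proton instead of cyclising. The new ring-fusion centre is α to a ketone and can epimerise. Above all, the step does nothing for ring D.
- Comparison: for the AB half this route is as strong as the chosen one or stronger, since it is shorter than the path to 43 and needs no asymmetric catalysis if the carbinol is bought in. The chosen strategy offers in its place a regio- and stereocontrolled construction of the oxepane on a rigid decalin. It reaches its AB half without cationic intermediates.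

**Alternative 2:** Ring C is cut at the bond from the quaternary carbon to the first CH2 of the future ring-D chain and at the bond from the neighbouring CH to the tether. Cyclohexanone A3 goes back to the enantiopure silyloxy enone A4. Forward, a copper-catalysed 1,4-addition delivers the homoprenyl chain anti to the silyloxy group, and the enolate is allylated.
- For: the quaternary centre and its neighbour are set in one step. The chain carries every carbon of ring D. The allyl group already holds the tether carbons, so the four homologation steps 19–22 of the present route would not be needed.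
- Against: ring D would have to close by a 7-endo epoxide opening at the tertiary carbon, in competition with 6-exo closure to a tetrahydropyran, and the CH(OH) centre would depend on a reagent-controlled epoxidation. The ketone of A3 must become a carbinol whose methyl is syn-axial to the angular methyl. Direct methyl addition gives the other epimer, so a detour is needed.
- Comparison: A3 is stronger on step economy for ring C and the tether. The chosen route is stronger on ring D: the O–C bond forms with retention and without an exo/endo choice, the carbinol next to it is set by axial attack on a chair, and the ring-C carbinol comes from enolate hydroxylation anti to the angular methyl.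

**Alternative 3:** The AB half is cut at the bond between the two ring-fusion carbons and at the bond from the ring-A CH2 to the oxygenated carbon. Octalone A5 goes back to trienone A6, which already carries the complete CD half. Forward, the vinyl ketone of A6 adds to its tethered alkoxy diene in an intramolecular Diels–Alder reaction.
- For: both rings, the cis ring fusion and the ring-A alkene in its final place arise in one concerted step.
- Against: the diene is substituted at three of its four carbons and its terminus sits on the quaternary CMe2, so the reaction should be slow and the diene geometry hard to secure. All CD stereocentres are remote from the reacting π-systems, so the facial sense, and with it the configuration of AB relative to CD, is not controlled. The ring-B ketone still has to become the tertiary carbinol and the allylic ether the enone. The oxepane half is again taken for granted.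
- Comparison: on the cis ring fusion this route is stronger than the kinetic protonation used here. The chosen route offers separate absolute control of each half and places its uncertain key step early, on material made from a cheap enantiopure diketone.

Key step: step 12

## Remarks before the steps

- β denotes the face of the decalin that carries the angular methyl group, α the opposite face. Decalin positions are numbered as in the Wieland–Miescher ketone (C1 saturated ketone, C6 enone carbonyl, C4a and C8a ring fusion).
- Remark on the chemistry: the acyl group on the α-oxygen that steers the Baeyer–Villiger migration is taken as a 2,2,2-trichloroethyl carbonate and not a benzoate, because zinc removes it without touching the ε-lactone. The tertiary hydroxyl of ring C is carried as its TBS ether.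
- Assumption: the rhodium–(R)-BINAP catalyst is taken to show the same facial sense on 4,4-dimethylcyclohex-2-en-1-one as on cyclohex-2-enone. If it does not, (S)-BINAP is used.

## Route

### Part 1: ring-CD fragment up to the decalone (steps 1–11)

Step 1
Reactants: 1 (R)-Wieland–Miescher ketone
Product: 2 6,6-ethylenedithio ketal of 1 (dithiolane at the enone carbonyl, alkene kept at C4a=C5)
Conditions: HSCH2CH2SH, p-TsOH (cat.), AcOH, rt
Reagents that add atoms: ethane-1,2-dithiol, SCCS
Why: Acid-catalysed thioketalisation is much faster at the conjugated carbonyl than at the ketone next to the quaternary carbon, and the dithiolane holds the alkene in place.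

Step 2
Reactants: 2 dithiolane
Product: 3 (8aR)-8a-methyl-3,4,6,7,8,8a-hexahydronaphthalen-1(2H)-one
Conditions: Raney Ni (W-2, acetone-deactivated), EtOH, reflux
Reagents that add atoms: none
Why: Reductive desulfurisation replaces both C–S bonds by C–H, which removes the enone oxygen and leaves the trisubstituted alkene that later carries the ketone oxygen and the ring-fusion hydrogen.

Step 3
Reactants: 3 octalinone
Product: 5 2,8a-dimethyl octalinone (C2 epimers), via lithium enolate 4 (not isolated)
Conditions: LiN(iPr)2, THF, −78 °C; MeI, −78 → 0 °C
Reagents that add atoms: iodomethane, CI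
Why: The ketone can enolise only toward C2 because the other α-carbon is quaternary, so enolate methylation is regiospecific; the C2 configuration is erased in the next step.

Step 4
Reactants: 5 methyl ketone
Product: 7 2α-hydroxy-2β-methyl ketone (methyl cis, hydroxyl trans to the angular methyl), via potassium enolate 6 (not isolated)
Conditions: KN(SiMe3)2, THF, −78 °C; 2-(phenylsulfonyl)-3-phenyloxaziridine; aq. NH4Cl
Reagents that add atoms: 2-(phenylsulfonyl)-3-phenyloxaziridine, O=S(=O)(c1ccccc1)N1OC1c1ccccc1
Why: Enolate hydroxylation by oxygen transfer from the oxaziridine; the pseudoaxial angular methyl shields the β-face of the tetrasubstituted enolate, so oxygen should enter on the α-face and the methyl group ends syn to the angular methyl, as in ring C of the target.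

Step 5
Reactants: 7 hydroxy ketone
Product: 8 tertiary TBS ether of 7
Conditions: TBSOTf, 2,6-lutidine, CH2Cl2, 0 °C → rt
Reagents that add atoms: tert-butyldimethylsilyl triflate, CC(C)(C)[Si](C)(C)OS(=O)(=O)C(F)(F)F
Why: Silylation of the tertiary alcohol with the silyl triflate; the ketone has no enolisable hydrogen left, so only the oxygen reacts.

Step 6
Reactants: 8 silyloxy ketone
Product: 9 1-methylene compound (exocyclic alkene at C1, ring alkene at C4a=C5)
Conditions: Cp2TiMe2, toluene, 75 °C
Reagents that add atoms: dimethyltitanocene, C[Ti](C)(C1C=CC=C1)C1C=CC=C1
Why: Petasis methylenation; the titanium methylidene formed on heating olefinates hindered, non-enolisable ketones flanked by two fully substituted carbons, where phosphorus ylides are too bulky.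

Step 7
Reactants: 9 diene
Product: 11 diol (1β-CH2OH, 5α-OH, 4aα-H, trans-decalin), via bis(alkylborane) 10 (not isolated)
Conditions: BH3·THF (excess), THF, 0 °C → rt; NaOH, H2O2
Reagents that add atoms: hydrogen peroxide, OO
Why: Hydroboration–oxidation of both alkenes; boron adds to the less substituted carbon and on the α-face of each alkene, away from the axial methyl groups, which should give the equatorial hydroxymethyl group at C1, the trans ring fusion and the equatorial C5 alcohol.

Step 8
Reactants: 11 diol
Product: 12 primary TBS ether with free C5 alcohol
Conditions: TBSCl, imidazole, CH2Cl2, 0 °C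
Reagents that add atoms: tert-butyldimethylsilyl chloride, CC(C)(C)[Si](C)(C)Cl
Why: The primary hydroxyl is silylated far faster than the secondary hydroxyl next to the ring fusion.

Step 9
Reactants: 12 secondary alcohol
Product: 13 trans-decalin-5-one
Conditions: Dess–Martin periodinane, NaHCO3, CH2Cl2, rt
Reagents that add atoms: none
Why: Oxidation of the secondary alcohol under buffered, non-epimerising conditions; the trans ring fusion is in any case the stable arrangement of this decalone.

Step 10
Reactants: 13 decalone
Product: 16 6α-hydroxy-5-ketone (axial hydroxyl, trans to the angular methyl), via trimethylsilyl enol ether 14 (not isolated), via silyloxy ketone 15 (not isolated)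
Conditions: LiN(iPr)2, Me3SiCl, THF, −78 °C; mCPBA, NaHCO3, CH2Cl2, 0 °C; citric acid, MeOH
Reagents that add atoms: 3-chloroperbenzoic acid, OOC(=O)c1cccc(Cl)c1
Why: Rubottom oxidation; kinetic enolisation takes the CH2 and not the ring-fusion CH, the peracid attacks the enol ether on the α-face (axial at C6 and opposite the angular methyl that is syn-axial to C5), and mild acid frees the axial hydroxyl without epimerisation.

Step 11
Reactants: 16 hydroxy ketone
Product: 17 6α-(2,2,2-trichloroethoxycarbonyloxy)-5-ketone (precursor of the key step)
Conditions: ClCO2CH2CCl3, pyridine, CH2Cl2, 0 °C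
Reagents that add atoms: 2,2,2-trichloroethyl chloroformate, ClC(=O)OCC(Cl)(Cl)Cl
Why: Acylation of the secondary alcohol under mild base at low temperature, so that the axial α-oxygenated centre is not epimerised; the carbonate makes the oxygenated α-carbon electron-poor.

### Part 2: key step and the oxepane (steps 12–17)

Step 12
Reactants: 17 α-carbonate decalone
Product: 18 trans-fused ε-lactone (oxepan-2-one with the ring oxygen on the ring-fusion CH)
Conditions: CF3CO3H [from (CF3CO)2O and H2O2·urea], Na2HPO4, CH2Cl2, 0 °C → rt
Reagents that add atoms: trifluoroperacetic acid, OOC(=O)C(F)(F)F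
Why: Trifluoroperacetic acid adds to the C5 carbonyl to give the tetrahedral peroxy adduct; the C4a–C5 bond, held anti to the O–O bond, shifts to oxygen as trifluoroacetate leaves. The closest known reaction type is the Baeyer–Villiger oxidation of α-acyloxy cyclohexanones, in which the non-oxygenated, more electron-rich secondary carbon migrates. Ring D is not closed by attack of a tethered nucleophile; it arises by 1,2-shift ring expansion of the cyclohexanone, so no exo or endo mode has to be met. No new stereocentre forms: the migrating carbon keeps its configuration, so the trans relation between the O–CH and the angular methyl is carried over, and C6 is untouched because the medium is not basic. The selectivity needed is migration of the ring-fusion carbon rather than the oxygenated carbon; it is secured by the electron-withdrawing carbonate on C6 and by the attachment of C4a to the quaternary carbon. The buffer keeps the silyl ethers intact, and no other group in 17 is oxidisable by the peracid.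

Step 13
Reactants: 18 carbonate lactone
Product: 19 α-hydroxy lactone
Conditions: Zn, AcOH, THF, rt
Reagents that add atoms: none
Why: Zinc reduces the trichloroethyl group with β-elimination and the carbonate loses CO2; the lactone and the silyl ethers are inert to these conditions, which a basic ester cleavage would not guarantee.

Step 14
Reactants: 19 hydroxy lactone
Product: 20 α-TBS-oxy lactone
Conditions: TBSOTf, 2,6-lutidine, CH2Cl2, 0 °C
Reagents that add atoms: tert-butyldimethylsilyl triflate, CC(C)(C)[Si](C)(C)OS(=O)(=O)C(F)(F)F
Why: Silylation leaves the lactone as the only carbonyl group in the molecule, which the next step requires.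

Step 15
Reactants: 20 lactone
Product: 21 exocyclic enol ether (2-methyleneoxepane)
Conditions: Cp2TiMe2, toluene, 70 °C, dark
Reagents that add atoms: dimethyltitanocene, C[Ti](C)(C1C=CC=C1)C1C=CC=C1
Why: Petasis methylenation converts the lactone carbonyl into the enol ether; the reagent is not basic, so the α-silyloxy centre is safe.

Step 16
Reactants: 21 enol ether
Product: 22 spiro-cyclopropane (4-oxaspiro[2.6]nonane unit)
Conditions: Et2Zn, CH2I2, CH2Cl2, 0 °C → rt
Reagents that add atoms: diiodomethane, ICI
Why: Simmons–Smith cyclopropanation (Furukawa conditions) of the electron-rich 1,1-disubstituted enol ether; the spiro carbon carries two equivalent CH2 groups and is no stereocentre.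

Step 17
Reactants: 22 cyclopropane
Product: 23 2,2-dimethyloxepane (CMe2–O unit of ring D)
Conditions: H2 (4 atm), PtO2, AcOH, rt
Reagents that add atoms: none
Why: Hydrogenolysis of a 1,1-disubstituted cyclopropane over platinum cleaves the unsubstituted CH2–CH2 bond, so the spiro ring becomes two methyl groups on the carbon bound to the ring oxygen.

### Part 3: tether homologation (steps 18–22)

Step 18
Reactants: 23 tris-silyl ether
Product: 24 primary alcohol
Conditions: HF·pyridine, pyridine, THF, 0 °C
Reagents that add atoms: none
Why: The primary silyl ether is cleaved much faster than the secondary one next to CMe2 and the tertiary one.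

Step 19
Reactants: 24 alcohol
Product: 25 aldehyde
Conditions: Dess–Martin periodinane, NaHCO3, CH2Cl2, rt
Reagents that add atoms: none
Why: Buffered oxidation to the aldehyde, whose formyl group is already equatorial, so there is no drive to epimerise.

Step 20
Reactants: 25 aldehyde
Product: 26 vinyl compound
Conditions: Ph3PCH3Br, KN(SiMe3)2, THF, −78 → 0 °C
Reagents that add atoms: methyltriphenylphosphonium bromide, C[P+](c1ccccc1)(c1ccccc1)c1ccccc1.[Br-]
Why: Wittig methylenation; the small ylide reaches the hindered aldehyde at low temperature, which limits β-elimination of the silyloxy group.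

Step 21
Reactants: 26 alkene
Product: 28 2-hydroxyethyl compound, via B-alkyl-9-BBN 27 (not isolated)
Conditions: 9-BBN, THF, rt; NaOH, H2O2
Reagents that add atoms: hydrogen peroxide, OO
Why: Hydroboration with the bulky borane places boron on the terminal carbon only; oxidation gives the primary alcohol.

Step 22
Reactants: 28 alcohol
Product: 29 2-iodoethyl compound (ring-CD fragment)
Conditions: I2, PPh3, imidazole, CH2Cl2, rt
Reagents that add atoms: iodine, II
Why: Appel-type iodination of an unhindered primary alcohol; the silyl ethers and the cyclic ether are inert.

### Part 4: ring-AB fragment (steps 23–29)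

Step 23
Reactants: 30 2-bromobut-1-ene
Product: 32 9-(but-1-en-2-yl)-9-borabicyclo[3.3.1]nonane, via Grignard reagent 31 (not isolated)
Conditions: Mg, THF; 9-MeO-9-BBN, −78 °C → rt
Reagents that add atoms: 9-methoxy-9-borabicyclo[3.3.1]nonane, COB1C2CCCC1CCC2
Why: Grignard formation and transmetalation to boron give the alkenylborane that transfers only its alkenyl group to rhodium.

Step 24
Reactants: 33 4,4-dimethylcyclohex-2-en-1-one; 32 alkenylborane
Product: 36 (2S,3S)-2-allyl-3-(but-1-en-2-yl)-4,4-dimethylcyclohexan-1-one (trans), via boron enolate 34 (not isolated), via lithium enolate 35 (not isolated)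
Conditions: [Rh(OMe)(cod)]2 (cat.), (R)-BINAP, toluene, 80 °C; n-BuLi, THF, −78 °C; allyl bromide, −78 → 0 °C
Reagents that add atoms: allyl bromide, C=CCBr
Why: Rhodium-catalysed asymmetric conjugate addition (Hayashi–Miyaura type) of the alkenylborane gives a boron enolate with the double bond fixed between C1 and C2, and the BINAP ligand sets C3. After exchange to the lithium enolate the allyl group enters anti to the C3 substituent.

Step 25
Reactants: 36 ketone
Product: 37 tertiary alcohol (methyl cis to allyl, hydroxyl trans to allyl and cis to the C3 substituent)
Conditions: MeAl(O-2,6-tBu2-4-MeC6H2)2 (from Me3Al and the phenol), toluene, −78 °C; MeLi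
Reagents that add atoms: methyllithium, [Li]C
Why: Carbonyl methylation with the carbonyl bound to the bulky aluminium phenoxide; methyllithium then attacks from the face opposite the C3 alkenyl group, which is axial attack in the diequatorial chair and equatorial attack in the diaxial chair, so in both the methyl ends cis to the allyl group.

Step 26
Reactants: 37 tertiary alcohol
Product: 38 triethylsilyl ether
Conditions: Et3SiOTf, 2,6-lutidine, CH2Cl2, 0 °C
Reagents that add atoms: triethylsilyl triflate, CC[Si](CC)(CC)OS(=O)(=O)C(F)(F)F
Why: Silylation prevents lactol formation with the aldehyde made next and protects the alcohol in the organometallic steps.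

Step 27
Reactants: 38 diene
Product: 40 keto aldehyde (propanoyl on C3, 2-oxoethyl on C2), via bis-ozonide 39 (not isolated)
Conditions: O3, CH2Cl2, −78 °C; PPh3
Reagents that add atoms: ozone, [O-][O+]=O
Why: Ozonolysis with reductive work-up turns the 1,1-disubstituted alkene into the ethyl ketone and the allyl group into the aldehyde in one operation.

Step 28
Reactants: 40 keto aldehyde
Product: 41 bicyclic 2-methyl enone (mixture of epimers at the ring-fusion carbon next to the carbonyl)
Conditions: KOH, MeOH, 0 °C → rt
Reagents that add atoms: none
Why: Intramolecular aldol condensation; only the CH2 of the ethyl ketone can reach the aldehyde through a six-membered ring, since every other enolate would have to close a four-membered ring.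

Step 29
Reactants: 41 enone mixture
Product: 43 cis-fused enone, via lithium enolate 42 (not isolated)
Conditions: LiN(iPr)2, THF, −78 °C; 2,6-di-tert-butyl-4-methylphenol, −78 °C
Reagents that add atoms: none
Why: Kinetic protonation of the cross-conjugated enolate formed by α′-deprotonation; the hindered proton donor should approach the enolate carbon, which is exocyclic to ring B, from the equatorial side, opposite the axial methyl of the carbinol carbon. This places the acyl carbon axial and gives the cis ring fusion, as known for exocyclic enolates and 1-decalone enolates.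

### Part 5: fragment union and end game (steps 30–32)

Step 30
Reactants: 29 iodide; 43 cis-fused enone
Product: 46 tertiary allylic alcohol (carbinol epimers), via alkyllithium 44 (not isolated), via organocerium reagent 45 (not isolated)
Conditions: t-BuLi, Et2O–pentane, −78 °C; CeCl3, THF, −78 °C; then 43
Reagents that add atoms: none
Why: Iodine–lithium exchange, transmetalation to the non-basic organocerium reagent and 1,2-addition to the hindered enone carbonyl; enolisation is suppressed, so the cis ring fusion is kept, and the new carbinol centre is removed in the next step.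

Step 31
Reactants: 46 tertiary allylic alcohol
Product: 47 tris-silyl ether of the target
Conditions: [C5H5NH][CrO3Cl], NaOAc, 4 Å molecular sieves, CH2Cl2, rt
Reagents that add atoms: pyridinium chlorochromate, [O-][Cr](=O)(=O)Cl.c1cc[nH+]cc1
Why: Dauben–Babler oxidative transposition; the chromate ester of the tertiary allylic alcohol undergoes a [3,3] shift and the secondary allylic chromate is oxidised to the enone. The ring-fusion CH becomes the γ-carbon and is not touched.

Step 32
Reactants: 47 tris-silyl ether
Product: 48 target
Conditions: HF·pyridine, THF, 0 → 40 °C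
Reagents that add atoms: none
Why: Cleavage of the three silyl ethers by fluoride in a buffered, weakly acidic medium that should spare the tertiary alcohols, the tert-alkyl ether and the base-sensitive γ-centre of the enone.

## Compound list

1 | (R)-Wieland–Miescher ketone, (8aR)-8a-methyl-3,4,8,8a-tetrahydronaphthalene-1,6(2H,7H)-dione | C[C@@]12CCC(=O)C=C1CCCC2=O | starting material
2 | 6,6-ethylenedithio ketal of 1 | C[C@@]12CCC3(SCCS3)C=C1CCCC2=O | intermediate
3 | (8aR)-8a-methyl-3,4,6,7,8,8a-hexahydronaphthalen-1(2H)-one | C[C@@]12CCCC=C1CCCC2=O | intermediate
4 | lithium enolate of 3 | C[C@@]12CCCC=C1CCC=C2O[Li] | intermediate (not isolated)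
5 | 2,8a-dimethyl octalinone, C2 epimers | C[C@@]12CCCC=C1CCC(C)C2=O | intermediate
6 | potassium enolate of 5 | C[C@@]12CCCC=C1CCC(C)=C2O[K] | intermediate (not isolated)
7 | (2S,8aR)-2-hydroxy-2,8a-dimethyl octalinone (2α-OH, 2β-Me) | C[C@@]12CCCC=C1CC[C@](C)(O)C2=O | intermediate
8 | tertiary TBS ether of 7 | C[C@@]12CCCC=C1CC[C@](C)(O[Si](C)(C)C(C)(C)C)C2=O | intermediate
9 | 1-methylene-2α-TBS-oxy-2β,8a-dimethyl octalin | C[C@@]12CCCC=C1CC[C@](C)(O[Si](C)(C)C(C)(C)C)C2=C | intermediate
10 | bis(alkylborane) from 9 (boron on the exocyclic carbon and on C5) | BC[C@H]1[C@]2(C)CCC[C@H](B)[C@H]2CC[C@]1(C)O[Si](C)(C)C(C)(C)C | intermediate (not isolated)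
11 | trans-decalin diol (1β-CH2OH, 5α-OH, 4aα-H, 2α-OTBS) | OC[C@H]1[C@]2(C)CCC[C@H](O)[C@H]2CC[C@]1(C)O[Si](C)(C)C(C)(C)C | intermediate
12 | primary TBS ether of 11 | CC(C)(C)[Si](C)(C)OC[C@H]1[C@]2(C)CCC[C@H](O)[C@H]2CC[C@]1(C)O[Si](C)(C)C(C)(C)C | intermediate
13 | trans-decalin-5-one | CC(C)(C)[Si](C)(C)OC[C@H]1[C@]2(C)CCCC(=O)[C@H]2CC[C@]1(C)O[Si](C)(C)C(C)(C)C | intermediate
14 | trimethylsilyl enol ether of 13 (C5=C6) | CC(C)(C)[Si](C)(C)OC[C@H]1[C@]2(C)CCC=C(O[Si](C)(C)C)[C@H]2CC[C@]1(C)O[Si](C)(C)C(C)(C)C | intermediate (not isolated)
15 | 6α-trimethylsilyloxy-5-ketone | CC(C)(C)[Si](C)(C)OC[C@H]1[C@]2(C)CC[C@H](O[Si](C)(C)C)C(=O)[C@H]2CC[C@]1(C)O[Si](C)(C)C(C)(C)C | intermediate (not isolated)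
16 | 6α-hydroxy-5-ketone | CC(C)(C)[Si](C)(C)OC[C@H]1[C@]2(C)CC[C@H](O)C(=O)[C@H]2CC[C@]1(C)O[Si](C)(C)C(C)(C)C | intermediate
17 | 6α-(2,2,2-trichloroethoxycarbonyloxy)-5-ketone (key-step precursor) | CC(C)(C)[Si](C)(C)OC[C@H]1[C@]2(C)CC[C@H](OC(=O)OCC(Cl)(Cl)Cl)C(=O)[C@H]2CC[C@]1(C)O[Si](C)(C)C(C)(C)C | intermediate
18 | trans-fused ε-lactone with α-carbonate (key-step product) | CC(C)(C)[Si](C)(C)OC[C@H]1[C@]2(C)CC[C@H](OC(=O)OCC(Cl)(Cl)Cl)C(=O)O[C@H]2CC[C@]1(C)O[Si](C)(C)C(C)(C)C | intermediate
19 | α-hydroxy ε-lactone | CC(C)(C)[Si](C)(C)OC[C@H]1[C@]2(C)CC[C@H](O)C(=O)O[C@H]2CC[C@]1(C)O[Si](C)(C)C(C)(C)C | intermediate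
20 | α-TBS-oxy ε-lactone | CC(C)(C)[Si](C)(C)OC[C@H]1[C@]2(C)CC[C@H](O[Si](C)(C)C(C)(C)C)C(=O)O[C@H]2CC[C@]1(C)O[Si](C)(C)C(C)(C)C | intermediate
21 | 2-methyleneoxepane (exocyclic enol ether) | CC(C)(C)[Si](C)(C)OC[C@H]1[C@]2(C)CC[C@H](O[Si](C)(C)C(C)(C)C)C(=C)O[C@H]2CC[C@]1(C)O[Si](C)(C)C(C)(C)C | intermediate
22 | spiro-cyclopropyl oxepane | CC(C)(C)[Si](C)(C)OC[C@H]1[C@]2(C)CC[C@H](O[Si](C)(C)C(C)(C)C)C3(CC3)O[C@H]2CC[C@]1(C)O[Si](C)(C)C(C)(C)C | intermediate
23 | 2,2-dimethyloxepane, tris-TBS ether | CC(C)(C)[Si](C)(C)OC[C@H]1[C@]2(C)CC[C@H](O[Si](C)(C)C(C)(C)C)C(C)(C)O[C@H]2CC[C@]1(C)O[Si](C)(C)C(C)(C)C | intermediate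
24 | primary alcohol of the perhydrobenzoxepine | OC[C@H]1[C@]2(C)CC[C@H](O[Si](C)(C)C(C)(C)C)C(C)(C)O[C@H]2CC[C@]1(C)O[Si](C)(C)C(C)(C)C | intermediate
25 | aldehyde | O=C[C@H]1[C@]2(C)CC[C@H](O[Si](C)(C)C(C)(C)C)C(C)(C)O[C@H]2CC[C@]1(C)O[Si](C)(C)C(C)(C)C | intermediate
26 | vinyl compound | C=C[C@H]1[C@]2(C)CC[C@H](O[Si](C)(C)C(C)(C)C)C(C)(C)O[C@H]2CC[C@]1(C)O[Si](C)(C)C(C)(C)C | intermediate
27 | B-alkyl-9-BBN from 26 | B1(CC[C@H]2[C@]3(C)CC[C@H](O[Si](C)(C)C(C)(C)C)C(C)(C)O[C@H]3CC[C@]2(C)O[Si](C)(C)C(C)(C)C)C2CCCC1CCC2 | intermediate (not isolated)
28 | 2-hydroxyethyl compound | OCC[C@H]1[C@]2(C)CC[C@H](O[Si](C)(C)C(C)(C)C)C(C)(C)O[C@H]2CC[C@]1(C)O[Si](C)(C)C(C)(C)C | intermediate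
29 | 2-iodoethyl compound (ring-CD fragment) | ICC[C@H]1[C@]2(C)CC[C@H](O[Si](C)(C)C(C)(C)C)C(C)(C)O[C@H]2CC[C@]1(C)O[Si](C)(C)C(C)(C)C | intermediate
30 | 2-bromobut-1-ene | C=C(Br)CC | starting material
31 | but-1-en-2-ylmagnesium bromide | C=C([Mg]Br)CC | intermediate (not isolated)
32 | 9-(but-1-en-2-yl)-9-borabicyclo[3.3.1]nonane | C=C(CC)B1C2CCCC1CCC2 | intermediate
33 | 4,4-dimethylcyclohex-2-en-1-one | CC1(C)CCC(=O)C=C1 | starting material
34 | boron enolate (9-BBN enol borinate of the 3-alkenyl ketone) | CC1(C)CCC(OB2C3CCCC2CCC3)=C[C@@H]1C(=C)CC | intermediate (not isolated)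
35 | lithium enolate of the 3-alkenyl ketone | CC1(C)CCC(O[Li])=C[C@@H]1C(=C)CC | intermediate (not isolated)
36 | (2S,3S)-2-allyl-3-(but-1-en-2-yl)-4,4-dimethylcyclohexan-1-one | O=C1CCC(C)(C)[C@@H](C(=C)CC)[C@@H]1CC=C | intermediate
37 | 2-allyl-3-(but-1-en-2-yl)-1,4,4-trimethylcyclohexan-1-ol (methyl cis to allyl, allyl trans to butenyl) | C[C@]1(O)CCC(C)(C)[C@@H](C(=C)CC)[C@@H]1CC=C | intermediate
38 | triethylsilyl ether of 37 | C[C@]1(O[Si](CC)(CC)CC)CCC(C)(C)[C@@H](C(=C)CC)[C@@H]1CC=C | intermediate
39 | bis-ozonide of 38 | C[C@]1(O[Si](CC)(CC)CC)CCC(C)(C)[C@@H](C2(CC)OCOO2)[C@@H]1CC1OCOO1 | intermediate (not isolated)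
40 | keto aldehyde (3-propanoyl, 2-(2-oxoethyl)) | C[C@]1(O[Si](CC)(CC)CC)CCC(C)(C)[C@@H](C(=O)CC)[C@@H]1CC=O | intermediate
41 | bicyclic 2-methyl enone, 2,5,8,8-tetramethyl-5-(triethylsilyloxy)-4a,5,6,7,8,8a-hexahydronaphthalen-1(4H)-one, epimers at C8a | CC1=CC[C@H]2C(C1=O)C(C)(C)CC[C@]2(C)O[Si](CC)(CC)CC | intermediate
42 | cross-conjugated lithium enolate of 41 | CC1=CC[C@H]2C(=C1O[Li])C(C)(C)CC[C@]2(C)O[Si](CC)(CC)CC | intermediate (not isolated)
43 | cis-fused enone (ring-AB fragment) | CC1=CC[C@H]2[C@@H](C1=O)C(C)(C)CC[C@]2(C)O[Si](CC)(CC)CC | intermediate
44 | alkyllithium from 29 | [Li]CC[C@H]1[C@]2(C)CC[C@H](O[Si](C)(C)C(C)(C)C)C(C)(C)O[C@H]2CC[C@]1(C)O[Si](C)(C)C(C)(C)C | intermediate (not isolated)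
45 | alkylcerium dichloride from 44 | Cl[Ce](Cl)CC[C@H]1[C@]2(C)CC[C@H](O[Si](C)(C)C(C)(C)C)C(C)(C)O[C@H]2CC[C@]1(C)O[Si](C)(C)C(C)(C)C | intermediate (not isolated)
46 | tertiary allylic alcohol (carbinol epimers) | CC1=CC[C@H]2[C@@H](C1(O)CC[C@H]1[C@]3(C)CC[C@H](O[Si](C)(C)C(C)(C)C)C(C)(C)O[C@H]3CC[C@]1(C)O[Si](C)(C)C(C)(C)C)C(C)(C)CC[C@]2(C)O[Si](CC)(CC)CC | intermediate
47 | tris-silyl ether of the target | CC1=C(CC[C@H]2[C@]3(C)CC[C@H](O[Si](C)(C)C(C)(C)C)C(C)(C)O[C@H]3CC[C@]2(C)O[Si](C)(C)C(C)(C)C)[C@@H]2[C@H](CC1=O)[C@@](C)(O[Si](CC)(CC)CC)CCC2(C)C | intermediate
48 | target | CC1=C(CC[C@H]2[C@]3(C)CC[C@H](O)C(C)(C)O[C@H]3CC[C@]2(C)O)[C@@H]2[C@H](CC1=O)[C@@](C)(O)CCC2(C)C | target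

## Step count and least certain steps

Total step count: 32. Longest linear sequence: 25 steps (steps 1–22, then 30–32). The ring-AB branch has 7 steps (23–29) before the union.

**Step 12 (key step).** What may go wrong: migration of the oxygenated carbon in competition with the ring-fusion carbon, which would give the acylal-type lactone; or acid-induced loss of the primary silyl ether and epimerisation of the axial α-carbonate before the oxidation is complete. Fallback: the order of oxygen insertion and α-oxygenation is reversed. Ketone 13, which has no α-oxygen, is oxidised with mCPBA and NaHCO3. Here the ring-fusion CH competes only with a CH2 and should migrate as the more substituted carbon, giving the trans-fused ε-lactone F1. The lithium enolate of F1 (LiN(iPr)2, −78 °C) is then hydroxylated with 2-(phenylsulfonyl)-3-phenyloxaziridine, expected mainly on the face away from the angular methyl, to give hydroxy lactone 19, where the route is rejoined. An epimer at the carbinol would have to be separated.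

**Step 24.** What may go wrong: slow transfer of the α-branched alkenyl group to rhodium and slow insertion at the β-carbon next to the quaternary centre, with hydrolysis of the borane taking over; low enantioselectivity; or incomplete allylation of the enolate. Fallback: the three-component coupling is run without asymmetric induction and the product is resolved. Enone 33 is treated with the Grignard reagent 31 under CuBr·SMe2 catalysis and the magnesium enolate is allylated, giving the racemic trans ketone F2. Condensation with (S)-1-amino-2-(methoxymethyl)pyrrolidine gives two diastereomeric hydrazones. The one derived from the (2S,3S) ketone, F3, is separated by chromatography and cleaved with aqueous oxalic acid to return ketone 36.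

**Step 29.** What may go wrong: poor facial selectivity of the protonation, competing γ-deprotonation, or re-equilibration of the cis ketone to the trans isomer during work-up. Fallback: the ring fusion is left uncorrected at the ketone stage and is adjusted thermodynamically at the end. Mixture 41 is taken through steps 30 and 31, which gives the trans-fused alcohol F4 and the trans-fused enone F5 beside their cis isomers. The γ ring-fusion centre of F5 is then equilibrated through the extended enolate (DBU, toluene, heat). In the enone the trans isomer has to hold the quaternary ring carbon in the plane of the tetrasubstituted alkene next to the tether, a strain the cis isomer avoids, so the equilibrium is expected to move toward 47; this expectation is not secure and would have to be tested.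

**Step 17.** What may go wrong: cleavage of a ring bond next to the oxygen-bearing carbon, which would give an ethyl group; acid-promoted opening of the cyclopropyl ether; or partial loss of silyl groups in acetic acid. Fallback: the second methyl group is introduced as a nucleophile and not by hydrogenolysis. Enol ether 21 is treated with methanol and pyridinium p-toluenesulfonate to give the methyl ketal F6. AlMe3 in CH2Cl2 at low temperature ionises F6 to the oxocarbenium ion and methylates it, giving the gem-dimethyl ether 23.

**Step 31.** What may go wrong: ionisation and dehydration of the hindered tertiary allylic alcohol to dienes in place of the chromate shift, or loss of the tertiary triethylsilyl ether in the acidic chromium medium. Fallback: transposition and oxidation are separated. Alcohol 46 is isomerised with catalytic Ph3SiOReO3 to the 1,3-transposed secondary allylic alcohol F7, which is favoured because its alkene is tetrasubstituted. F7 is then oxidised with MnO2 to enone 47.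

## Further compounds

F1 | step 12 | trans-fused ε-lactone without α-oxygen, from ketone 13 | CC(C)(C)[Si](C)(C)OC[C@H]1[C@]2(C)CCCC(=O)O[C@H]2CC[C@]1(C)O[Si](C)(C)C(C)(C)C
F2 | step 24 | racemic trans-2-allyl-3-(but-1-en-2-yl)-4,4-dimethylcyclohexan-1-one (both enantiomers) | O=C1CCC(C)(C)[C@@H](C(=C)CC)[C@@H]1CC=C.O=C1CCC(C)(C)[C@H](C(=C)CC)[C@H]1CC=C
F3 | step 24 | (S)-1-amino-2-(methoxymethyl)pyrrolidine hydrazone of ketone 36 | COC[C@@H]1CCCN1N=C1CCC(C)(C)[C@@H](C(=C)CC)[C@@H]1CC=C
F4 | step 29 | trans-fused epimer of allylic alcohol 46 | CC1=CC[C@H]2[C@H](C1(O)CC[C@H]1[C@]3(C)CC[C@H](O[Si](C)(C)C(C)(C)C)C(C)(C)O[C@H]3CC[C@]1(C)O[Si](C)(C)C(C)(C)C)C(C)(C)CC[C@]2(C)O[Si](CC)(CC)CC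
F5 | step 29 | trans-fused epimer of enone 47 | CC1=C(CC[C@H]2[C@]3(C)CC[C@H](O[Si](C)(C)C(C)(C)C)C(C)(C)O[C@H]3CC[C@]2(C)O[Si](C)(C)C(C)(C)C)[C@H]2[C@H](CC1=O)[C@@](C)(O[Si](CC)(CC)CC)CCC2(C)C
F6 | step 17 | 2-methoxy-2-methyloxepane (methyl ketal of the ring-D carbon, anomers) | CC(C)(C)[Si](C)(C)OC[C@H]1[C@]2(C)CC[C@H](O[Si](C)(C)C(C)(C)C)C(C)(OC)O[C@H]2CC[C@]1(C)O[Si](C)(C)C(C)(C)C
F7 | step 31 | 1,3-transposed secondary allylic alcohol (carbinol epimers) | CC1=C(CC[C@H]2[C@]3(C)CC[C@H](O[Si](C)(C)C(C)(C)C)C(C)(C)O[C@H]3CC[C@]2(C)O[Si](C)(C)C(C)(C)C)[C@@H]2[C@H](CC1O)[C@@](C)(O[Si](CC)(CC)CC)CCC2(C)C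
A1 | alternative 1 | cis-fused bicyclic vinylogous ester with tertiary triethylsilyl ether | CCOC1=C(C)C(=O)[C@@H]2[C@H](C1)[C@@](C)(O[Si](CC)(CC)CC)CCC2(C)C
A2 | alternative 1 | trimethylsilyl dienol ether of the 3-ethoxy-2-methylcyclohexenone carrying the tertiary chloride side chain | CCOC1=C(C)C(O[Si](C)(C)C)=C[C@H](C1)[C@@](C)(O[Si](CC)(CC)CC)CCC(C)(C)Cl
A3 | alternative 2 | 2-allyl-3-homoprenyl-3-methyl-4-(tert-butyldimethylsilyloxy)cyclohexanone | C=CC[C@H]1[C@](C)(CCC=C(C)C)[C@@H](O[Si](C)(C)C(C)(C)C)CCC1=O
A4 | alternative 2 | (S)-4-(tert-butyldimethylsilyloxy)-3-methylcyclohex-2-en-1-one | CC1=CC(=O)CC[C@@H]1O[Si](C)(C)C(C)(C)C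
A5 | alternative 3 | cis-fused octalone with allylic 4-methoxybenzyl ether and attached ring-CD half | CC1=C(CC[C@H]2[C@]3(C)CC[C@H](O[Si](C)(C)C(C)(C)C)C(C)(C)O[C@H]3CC[C@]2(C)O)[C@@H]2[C@H](C[C@H]1OCc3ccc(OC)cc3)C(=O)CCC2(C)C
A6 | alternative 3 | open-chain trienone (vinyl ketone tethered to the 1-alkoxy diene) with attached ring-CD half | COc1ccc(CO/C=C(C)/C(CC[C@H]2[C@]3(C)CC[C@H](O[Si](C)(C)C(C)(C)C)C(C)(C)O[C@H]3CC[C@]2(C)O)=C/C(C)(C)CCC(=O)C=C)cc1
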